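**Plan**
- Retrosynthesis: the three aryl silyl ethers come off last. The carbinol C–H is cut back to an isopropenyl ketone and the carbinol–isopropenyl C–C bond to an acetal-masked arylacetaldehyde. Ring C is cut at O1–C2/C2–C3 (one-carbon unit), C3–C4 (benzyl Grignard) and C4–C4a (formyl group). Ring A is cut at C8a–C8, C7–C6 and C4a–C8a into a cyclobutenone and a 1-siloxyalkyne.
- Forward: ring A is made first from two ynol silyl ethers and ketene; C4 and the C3–aryl unit (ring B) are then attached at the free C4a position, ring C is closed with a one-carbon reagent, and the C6 side chain is finished on the intact isoflavone.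
- Enabling feature: ring A is a fully substituted benzene in which oxygen at C5, C7 and C8a alternates with carbon at C4a, C6 and C8. A vinylketene (C8a, C6, C5, C4a) and a siloxyalkyne (C8, C7) deliver this pattern with the three oxygens already told apart and with different carbon chains at C6 and C8.
- Protecting groups: all phenol oxygens travel as triisopropylsilyl ethers, so that one buffered fluoride treatment ends the synthesis without acid.
- Stereochemistry: the single stereocentre, the (R)-carbinol of the C6 side chain, is set by Corey–Bakshi–Shibata reduction of enone 29 with the (S)-oxazaborolidine.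

Key step: step 5

Remark: ring positions of all intermediates are given in isoflavone numbering (O1, C2–C4, C4a, C5–C8, C8a); the target carbinol reads as R from its SMILES; 4,4-diethoxybut-1-yne is taken as a purchasable building block and ketene as generated on demand from acetone. TIPS = triisopropylsilyl.

**Route**

Step 1
Reactants: 1 4,4-diethoxybut-1-yne
Product: 4 [(4,4-diethoxybut-1-yn-1-yl)oxy]triisopropylsilane, via lithium acetylide 2 (not isolated), via lithium ynolate 3 (not isolated)
Conditions: n-BuLi, THF, −78 °C; t-BuOOLi (from t-BuOOH and LiHMDS), −78 → 0 °C; TIPSOTf, −78 °C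
Reagents that add atoms: tert-butyl hydroperoxide CC(C)(C)OO; triisopropylsilyl triflate CC(C)[Si](C(C)C)(C(C)C)OS(=O)(=O)C(F)(F)F
Why: Oxidation of a lithium acetylide by lithium tert-butyl peroxide gives the ynolate, which the silyl triflate traps on oxygen; this is the standard entry to TIPS ynol ethers and the acetal is inert to the basic medium.

Step 2
Reactants: 4 ynol silyl ether
Product: 5 2-(2,2-diethoxyethyl)-3-(triisopropylsilyloxy)cyclobut-2-en-1-one
Conditions: CH2=C=O (excess, bubbled), CH2Cl2, 0 °C → rt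
Reagents that add atoms: ketene C=C=O
Why: Ketene–ynol ether [2+2] cycloaddition in which the alkyne carbon remote from oxygen attacks the ketene carbonyl carbon, placing the side chain at C2 and the siloxy group at C3 with C4 as CH2; the chain is carried by the alkyne because a substituted ketene would deliver it to C4.

Step 3
Reactants: 6 1-bromo-3-methylbut-2-ene (prenyl bromide)
Product: 7 5-methylhex-4-en-1-yne
Conditions: HC≡CMgBr (2 equiv), CuCl (cat.), THF, 0 → 50 °C
Reagents that add atoms: ethynylmagnesium bromide C#C[Mg]Br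
Why: Copper-catalysed SN2 coupling of an alkynyl Grignard reagent with an allylic bromide, attack at the primary terminus avoiding a quaternary carbon and giving the skipped enyne.

Step 4
Reactants: 7 5-methylhex-4-en-1-yne
Product: 10 triisopropyl[(5-methylhex-4-en-1-yn-1-yl)oxy]silane, via lithium acetylide 8 (not isolated), via lithium ynolate 9 (not isolated)
Conditions: n-BuLi, THF, −78 °C; t-BuOOLi (from t-BuOOH and LiHMDS), −78 → 0 °C; TIPSOTf, −78 °C
Reagents that add atoms: tert-butyl hydroperoxide CC(C)(C)OO; triisopropylsilyl triflate CC(C)[Si](C(C)C)(C(C)C)OS(=O)(=O)C(F)(F)F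
Why: Same acetylide oxidation and O-silylation as in step 1, the terminal alkyne C–H being far more acidic than the doubly allylic/propargylic CH2.

Step 5
Reactants: 5 siloxycyclobutenone; 10 prenyl ynol silyl ether (1.5 equiv)
Product: 15 4-(2,2-diethoxyethyl)-2-(3-methylbut-2-enyl)-3,5-bis(triisopropylsilyloxy)phenol, via vinylketene 11 (not isolated), via vinylcyclobutenone 12 (not isolated), via dienylketene 13 (not isolated), via cyclohexadienone 14 (not isolated)
Conditions: PhMe, sealed tube, 80 °C then 120 °C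
Reagents that add atoms: none
Why: Thermal 4π electrocyclic opening of 5 gives vinylketene 11, whose ketene C=C undergoes [2+2] cycloaddition with 10 to give vinylcyclobutenone 12 (new bonds C8a–C8 and C7–C6); 12 opens again to dienylketene 13, which closes by 6π electrocyclisation (bond C4a–C8a) to cyclohexadienone 14 and tautomerises to phenol 15. The closest known reaction type is the Danheiser benzannulation of cyclobutenones with siloxyalkynes; the 3-siloxy group on the cyclobutenone extends the usual alkyl and aryl cases, so the first ring opening may need the upper end of the temperature range. Ring A, the only ring closed, forms by a thermally allowed disrotatory 6π closure of the dienylketene that has the ketene and siloxyvinyl groups cis, and enolisation to the arene makes it irreversible. No stereocentre results, because the quaternary carbon of 12 becomes aromatic C6. The one selectivity required is the orientation of the [2+2] step: the carbon of 10 remote from oxygen is the nucleophilic terminus and bonds to the ketene carbonyl carbon, which puts prenyl at C8 beside the new C8a hydroxyl and the silyl ether at C7, so the oxygens emerge as free OH (C8a), silyl ether from 5 (C5) and silyl ether from 10 (C7), with C4a the only unsubstituted carbon.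

Step 6
Reactants: 15 phenol
Product: 17 5-(2,2-diethoxyethyl)-2-hydroxy-3-(3-methylbut-2-enyl)-4,6-bis(triisopropylsilyloxy)benzaldehyde, via salicyl alcohol 16 (not isolated)
Conditions: MgCl2, Et3N, (CH2O)n, MeCN, 80 °C; aq. NH4Cl work-up
Reagents that add atoms: formaldehyde (as paraformaldehyde) C=O
Why: Magnesium-mediated ortho-formylation of a phenol (Casnati–Skattebøl reaction), in which the magnesium phenoxide delivers formaldehyde to the only free ortho carbon (C4a) and a second formaldehyde oxidises salicyl alcohol 16 by hydride transfer, under basic conditions that spare acetal, prenyl group and silyl ethers.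

Step 7
Reactants: 18 4-hydroxybenzaldehyde
Product: 19 4-(triisopropylsilyloxy)benzaldehyde
Conditions: TIPSCl, imidazole, DMF, rt
Reagents that add atoms: triisopropylsilyl chloride CC(C)[Si](Cl)(C(C)C)C(C)C
Why: Standard silylation of a phenol with a silyl chloride and imidazole.

Step 8
Reactants: 19 silyloxybenzaldehyde
Product: 20 [4-(triisopropylsilyloxy)phenyl]methanol
Conditions: NaBH4, MeOH, 0 °C
Reagents that add atoms: none
Why: Borohydride reduction of an aromatic aldehyde to the benzylic alcohol.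

Step 9
Reactants: 20 benzylic alcohol
Product: 21 [4-(chloromethyl)phenoxy]triisopropylsilane
Conditions: SOCl2, CH2Cl2, 0 °C → rt
Reagents that add atoms: thionyl chloride O=S(Cl)Cl
Why: Chlorination of an electron-rich benzylic alcohol with thionyl chloride, the aryl TIPS ether tolerating the HCl released.

Step 10
Reactants: 17 salicylaldehyde; 21 benzyl chloride (3 equiv)
Product: 23 rac-1-[5-(2,2-diethoxyethyl)-2-hydroxy-3-(3-methylbut-2-enyl)-4,6-bis(triisopropylsilyloxy)phenyl]-2-[4-(triisopropylsilyloxy)phenyl]ethanol, via Grignard reagent 22 (not isolated)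
Conditions: 21, Mg, Et2O, 0 °C; then 17, THF, −78 → 0 °C
Reagents that add atoms: none
Why: Grignard addition to an aldehyde, one equivalent of 22 deprotonating the phenol and a second adding to the magnesium-chelated formyl group, which gives the carbinol as a racemate whose stereocentre is removed in step 11.

Step 11
Reactants: 23 diol
Product: 24 1-[5-(2,2-diethoxyethyl)-2-hydroxy-3-(3-methylbut-2-enyl)-4,6-bis(triisopropylsilyloxy)phenyl]-2-[4-(triisopropylsilyloxy)phenyl]ethanone
Conditions: Dess–Martin periodinane, CH2Cl2, 0 °C → rt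
Reagents that add atoms: none
Why: Dess–Martin oxidation of a secondary benzylic alcohol to the ketone under near-neutral conditions that should spare the hydrogen-bonded, fully substituted phenol, the prenyl alkene and the acetal.

Step 12
Reactants: 24 2-hydroxydeoxybenzoin
Product: 26 6-(2,2-diethoxyethyl)-8-(3-methylbut-2-enyl)-5,7-bis(triisopropylsilyloxy)-3-[4-(triisopropylsilyloxy)phenyl]-4H-chromen-4-one, via enaminone 25 (not isolated)
Conditions: Me2NCH(OMe)2, PhMe, 90 °C
Reagents that add atoms: N,N-dimethylformamide dimethyl acetal COC(OC)N(C)C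
Why: Enaminone formation at the activated methylene of a 2-hydroxydeoxybenzoin followed by 6-endo conjugate addition of the C8a hydroxyl and loss of dimethylamine (the standard one-carbon isoflavone closure), which can close ring C in one direction only because the C8a oxygen is the only free one.

Step 13
Reactants: 26 isoflavone acetal
Product: 27 2-{8-(3-methylbut-2-enyl)-4-oxo-5,7-bis(triisopropylsilyloxy)-3-[4-(triisopropylsilyloxy)phenyl]-4H-chromen-6-yl}acetaldehyde
Conditions: PPTS, acetone–H2O, 50 °C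
Reagents that add atoms: water O
Why: Mild acid-catalysed acetal hydrolysis, to which aryl TIPS ethers are stable; with both flanking oxygens silylated the arylacetaldehyde cannot close to a lactol or benzofuran.

Step 14
Reactants: 27 arylacetaldehyde
Product: 28 rac-6-(2-hydroxy-3-methylbut-3-enyl)-8-(3-methylbut-2-enyl)-5,7-bis(triisopropylsilyloxy)-3-[4-(triisopropylsilyloxy)phenyl]-4H-chromen-4-one
Conditions: CeCl3 (anhydrous), CH2=C(CH3)MgBr, THF, −78 °C
Reagents that add atoms: isopropenylmagnesium bromide C=C(C)[Mg]Br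
Why: 1,2-Addition of an alkenylcerium reagent to the aldehyde, its low basicity suppressing enolisation of the arylacetaldehyde and attack on the chromone; the carbinol forms as a racemate that is oxidised in step 15.

Step 15
Reactants: 28 racemic allylic alcohol
Product: 29 6-(3-methyl-2-oxobut-3-enyl)-8-(3-methylbut-2-enyl)-5,7-bis(triisopropylsilyloxy)-3-[4-(triisopropylsilyloxy)phenyl]-4H-chromen-4-one
Conditions: Dess–Martin periodinane, CH2Cl2, 0 °C; used at once
Reagents that add atoms: none
Why: Dess–Martin oxidation of a secondary allylic alcohol to the isopropenyl ketone without base, so the enone is not exposed to Michael donors.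

Step 16
Reactants: 29 enone
Product: 30 6-[(2R)-2-hydroxy-3-methylbut-3-enyl]-8-(3-methylbut-2-enyl)-5,7-bis(triisopropylsilyloxy)-3-[4-(triisopropylsilyloxy)phenyl]-4H-chromen-4-one
Conditions: (S)-2-methyl-CBS-oxazaborolidine (0.5 equiv), catecholborane, PhMe, −78 °C
Reagents that add atoms: none
Why: Corey–Bakshi–Shibata reduction in which the (S)-oxazaborolidine binds the ketone with the α-branched isopropenyl group as the large substituent and delivers hydride to the Si face to give the (R)-carbinol, catecholborane at −78 °C being chosen so that no alkene is hydroborated and the chromone carbonyl is left alone.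

Step 17
Reactants: 30 tris-silyl ether
Product: 31 5,7-dihydroxy-6-[(2R)-2-hydroxy-3-methylbut-3-enyl]-3-(4-hydroxyphenyl)-8-(3-methylbut-2-enyl)-4H-chromen-4-one (CNP0105386.1)
Conditions: TBAF, AcOH, THF, 0 °C → rt
Reagents that add atoms: none
Why: Fluoride cleavage of the three aryl silyl ethers, acetic acid buffering the phenoxides so that the pyranone ring, the prenyl group and the allylic alcohol are not affected and the stereocentre is not touched.

**Compound list**

1 | 4,4-diethoxybut-1-yne | C#CCC(OCC)OCC | starting material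
2 | (4,4-diethoxybut-1-yn-1-yl)lithium | [Li]C#CCC(OCC)OCC | intermediate (not isolated)
3 | lithium 4,4-diethoxybut-1-yn-1-olate | [Li]OC#CCC(OCC)OCC | intermediate (not isolated)
4 | [(4,4-diethoxybut-1-yn-1-yl)oxy]triisopropylsilane | CCOC(OCC)CC#CO[Si](C(C)C)(C(C)C)C(C)C | intermediate
5 | 2-(2,2-diethoxyethyl)-3-(triisopropylsilyloxy)cyclobut-2-en-1-one | CCOC(OCC)CC1=C(O[Si](C(C)C)(C(C)C)C(C)C)CC1=O | intermediate
6 | 1-bromo-3-methylbut-2-ene | CC(C)=CCBr | starting material
7 | 5-methylhex-4-en-1-yne | CC(C)=CCC#C | intermediate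
8 | (5-methylhex-4-en-1-yn-1-yl)lithium | [Li]C#CCC=C(C)C | intermediate (not isolated)
9 | lithium 5-methylhex-4-en-1-yn-1-olate | [Li]OC#CCC=C(C)C | intermediate (not isolated)
10 | triisopropyl[(5-methylhex-4-en-1-yn-1-yl)oxy]silane | CC(C)=CCC#CO[Si](C(C)C)(C(C)C)C(C)C | intermediate
11 | 2-(2,2-diethoxyethyl)-3-(triisopropylsilyloxy)buta-1,3-dien-1-one (vinylketene) | O=C=C(CC(OCC)OCC)C(=C)O[Si](C(C)C)(C(C)C)C(C)C | intermediate (not isolated)
12 | rac-4-(2,2-diethoxyethyl)-2-(3-methylbut-2-enyl)-3-(triisopropylsilyloxy)-4-[1-(triisopropylsilyloxy)vinyl]cyclobut-2-en-1-one | O=C1C(CC=C(C)C)=C(O[Si](C(C)C)(C(C)C)C(C)C)C1(CC(OCC)OCC)C(=C)O[Si](C(C)C)(C(C)C)C(C)C | intermediate (not isolated)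
13 | (3E)-4-(2,2-diethoxyethyl)-2-(3-methylbut-2-enyl)-3,5-bis(triisopropylsilyloxy)hexa-1,3,5-trien-1-one (dienylketene) | O=C=C(CC=C(C)C)/C(O[Si](C(C)C)(C(C)C)C(C)C)=C(/CC(OCC)OCC)C(=C)O[Si](C(C)C)(C(C)C)C(C)C | intermediate (not isolated)
14 | 4-(2,2-diethoxyethyl)-2-(3-methylbut-2-enyl)-3,5-bis(triisopropylsilyloxy)cyclohexa-2,4-dien-1-one | O=C1CC(O[Si](C(C)C)(C(C)C)C(C)C)=C(CC(OCC)OCC)C(O[Si](C(C)C)(C(C)C)C(C)C)=C1CC=C(C)C | intermediate (not isolated)
15 | 4-(2,2-diethoxyethyl)-2-(3-methylbut-2-enyl)-3,5-bis(triisopropylsilyloxy)phenol | Oc1cc(O[Si](C(C)C)(C(C)C)C(C)C)c(CC(OCC)OCC)c(O[Si](C(C)C)(C(C)C)C(C)C)c1CC=C(C)C | intermediate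
16 | 4-(2,2-diethoxyethyl)-6-(hydroxymethyl)-2-(3-methylbut-2-enyl)-3,5-bis(triisopropylsilyloxy)phenol | OCc1c(O)c(CC=C(C)C)c(O[Si](C(C)C)(C(C)C)C(C)C)c(CC(OCC)OCC)c1O[Si](C(C)C)(C(C)C)C(C)C | intermediate (not isolated)
17 | 5-(2,2-diethoxyethyl)-2-hydroxy-3-(3-methylbut-2-enyl)-4,6-bis(triisopropylsilyloxy)benzaldehyde | O=Cc1c(O)c(CC=C(C)C)c(O[Si](C(C)C)(C(C)C)C(C)C)c(CC(OCC)OCC)c1O[Si](C(C)C)(C(C)C)C(C)C | intermediate
18 | 4-hydroxybenzaldehyde | O=Cc1ccc(O)cc1 | starting material
19 | 4-(triisopropylsilyloxy)benzaldehyde | O=Cc1ccc(O[Si](C(C)C)(C(C)C)C(C)C)cc1 | intermediate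
20 | [4-(triisopropylsilyloxy)phenyl]methanol | OCc1ccc(O[Si](C(C)C)(C(C)C)C(C)C)cc1 | intermediate
21 | [4-(chloromethyl)phenoxy]triisopropylsilane | ClCc1ccc(O[Si](C(C)C)(C(C)C)C(C)C)cc1 | intermediate
22 | [4-(triisopropylsilyloxy)benzyl]magnesium chloride | Cl[Mg]Cc1ccc(O[Si](C(C)C)(C(C)C)C(C)C)cc1 | intermediate (not isolated)
23 | rac-1-[5-(2,2-diethoxyethyl)-2-hydroxy-3-(3-methylbut-2-enyl)-4,6-bis(triisopropylsilyloxy)phenyl]-2-[4-(triisopropylsilyloxy)phenyl]ethanol | OC(Cc1ccc(O[Si](C(C)C)(C(C)C)C(C)C)cc1)c1c(O)c(CC=C(C)C)c(O[Si](C(C)C)(C(C)C)C(C)C)c(CC(OCC)OCC)c1O[Si](C(C)C)(C(C)C)C(C)C | intermediate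
24 | 1-[5-(2,2-diethoxyethyl)-2-hydroxy-3-(3-methylbut-2-enyl)-4,6-bis(triisopropylsilyloxy)phenyl]-2-[4-(triisopropylsilyloxy)phenyl]ethanone | O=C(Cc1ccc(O[Si](C(C)C)(C(C)C)C(C)C)cc1)c1c(O)c(CC=C(C)C)c(O[Si](C(C)C)(C(C)C)C(C)C)c(CC(OCC)OCC)c1O[Si](C(C)C)(C(C)C)C(C)C | intermediate
25 | 3-(dimethylamino)-1-[5-(2,2-diethoxyethyl)-2-hydroxy-3-(3-methylbut-2-enyl)-4,6-bis(triisopropylsilyloxy)phenyl]-2-[4-(triisopropylsilyloxy)phenyl]prop-2-en-1-one | CN(C)C=C(C(=O)c1c(O)c(CC=C(C)C)c(O[Si](C(C)C)(C(C)C)C(C)C)c(CC(OCC)OCC)c1O[Si](C(C)C)(C(C)C)C(C)C)c1ccc(O[Si](C(C)C)(C(C)C)C(C)C)cc1 | intermediate (not isolated)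
26 | 6-(2,2-diethoxyethyl)-8-(3-methylbut-2-enyl)-5,7-bis(triisopropylsilyloxy)-3-[4-(triisopropylsilyloxy)phenyl]-4H-chromen-4-one | CCOC(OCC)Cc1c(O[Si](C(C)C)(C(C)C)C(C)C)c(CC=C(C)C)c2occ(-c3ccc(O[Si](C(C)C)(C(C)C)C(C)C)cc3)c(=O)c2c1O[Si](C(C)C)(C(C)C)C(C)C | intermediate
27 | 2-{8-(3-methylbut-2-enyl)-4-oxo-5,7-bis(triisopropylsilyloxy)-3-[4-(triisopropylsilyloxy)phenyl]-4H-chromen-6-yl}acetaldehyde | O=CCc1c(O[Si](C(C)C)(C(C)C)C(C)C)c(CC=C(C)C)c2occ(-c3ccc(O[Si](C(C)C)(C(C)C)C(C)C)cc3)c(=O)c2c1O[Si](C(C)C)(C(C)C)C(C)C | intermediate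
28 | rac-6-(2-hydroxy-3-methylbut-3-enyl)-8-(3-methylbut-2-enyl)-5,7-bis(triisopropylsilyloxy)-3-[4-(triisopropylsilyloxy)phenyl]-4H-chromen-4-one | C=C(C)C(O)Cc1c(O[Si](C(C)C)(C(C)C)C(C)C)c(CC=C(C)C)c2occ(-c3ccc(O[Si](C(C)C)(C(C)C)C(C)C)cc3)c(=O)c2c1O[Si](C(C)C)(C(C)C)C(C)C | intermediate
29 | 6-(3-methyl-2-oxobut-3-enyl)-8-(3-methylbut-2-enyl)-5,7-bis(triisopropylsilyloxy)-3-[4-(triisopropylsilyloxy)phenyl]-4H-chromen-4-one | C=C(C)C(=O)Cc1c(O[Si](C(C)C)(C(C)C)C(C)C)c(CC=C(C)C)c2occ(-c3ccc(O[Si](C(C)C)(C(C)C)C(C)C)cc3)c(=O)c2c1O[Si](C(C)C)(C(C)C)C(C)C | intermediate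
30 | 6-[(2R)-2-hydroxy-3-methylbut-3-enyl]-8-(3-methylbut-2-enyl)-5,7-bis(triisopropylsilyloxy)-3-[4-(triisopropylsilyloxy)phenyl]-4H-chromen-4-one | C=C(C)[C@H](O)Cc1c(O[Si](C(C)C)(C(C)C)C(C)C)c(CC=C(C)C)c2occ(-c3ccc(O[Si](C(C)C)(C(C)C)C(C)C)cc3)c(=O)c2c1O[Si](C(C)C)(C(C)C)C(C)C | intermediate
31 | 5,7-dihydroxy-6-[(2R)-2-hydroxy-3-methylbut-3-enyl]-3-(4-hydroxyphenyl)-8-(3-methylbut-2-enyl)-4H-chromen-4-one | C=C(C)[C@H](O)Cc1c(O)c(CC=C(C)C)c2occ(-c3ccc(O)cc3)c(=O)c2c1O | target

**Step count and risks**

Total step count: 17 (steps 7–9 prepare the benzyl chloride off the main line).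
Longest linear sequence: 12 steps (1, 2, 5, 6, 10–17 from alkyne 1; equally 3, 4, 5, 6, 10–17 from bromide 6).

Most likely to fail:

1. Step 5 (benzannulation). The 3-siloxy group stabilises cyclobutenone 5 as a vinylogous silyl ester, so the first ring opening may be slow. Decomposition of ynol ether 10 by silyl shift, silyl transfer from 5 to the product phenol, or acylation of the phenol by ketene 11 could then outrun the cascade. Fallback: generate the same vinylketene at room temperature by photochemical Wolff rearrangement instead of cyclobutenone opening. This sets out from ynol ether 10 and returns at phenol 15. Methyl pyruvate with TIPSOTf/Et3N should give methyl 2-(triisopropylsilyloxy)prop-2-enoate F1. MeNH(OMe)·HCl/i-PrMgCl converts it into N-methoxy-N-methyl-2-(triisopropylsilyloxy)prop-2-enamide F2. Addition of (3,3-diethoxypropyl)magnesium chloride gives 6,6-diethoxy-2-(triisopropylsilyloxy)hex-1-en-3-one F3. Deacylative diazo transfer (LiHMDS, CF3CO2CH2CF3; then MsN3, Et3N) gives 4-diazo-6,6-diethoxy-2-(triisopropylsilyloxy)hex-1-en-3-one F4. Irradiation of F4 with 10 (300 nm, ClCH2CH2Cl, rt, then 80 °C) should expel nitrogen, shift the siloxyvinyl group to give 11, and let the rest of the cascade run to 15.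

2. Step 2 (ketene cycloaddition). Ketene may dimerise faster than it adds to the hindered ynol ether 4, leaving 4 unchanged. Fallback: a more electrophilic ketene followed by reduction, setting out from 4 and returning at 5. Dichloroketene (Cl2CHCOCl, Et3N, hexane, 0 °C) should add with the same orientation to give 4,4-dichloro-2-(2,2-diethoxyethyl)-3-(triisopropylsilyloxy)cyclobut-2-en-1-one F5, and buffered zinc reduction (Zn, TMEDA, AcOH, EtOH, 0 °C) removes both chlorines to give 5.

3. Step 16 (enone reduction). Facial discrimination may be poor if the bulky 2,6-bis(silyloxy)benzyl group competes with isopropenyl for the role of the large substituent, and conjugate reduction of the enone may intrude. Fallback: Sharpless kinetic resolution instead of oxidation and reduction, setting out from racemic alcohol 28 and returning at 30 (steps 15 and 16 are skipped). With Ti(OiPr)4, L-(+)-diisopropyl tartrate, t-BuOOH (0.6 equiv) and 4 Å molecular sieves in CH2Cl2 at −20 °C, the (S)-enantiomer of 28 should be consumed as the erythro epoxy alcohol 6-{(2S)-2-hydroxy-2-[(2R)-2-methyloxiran-2-yl]ethyl}-8-(3-methylbut-2-enyl)-5,7-bis(triisopropylsilyloxy)-3-[4-(triisopropylsilyloxy)phenyl]-4H-chromen-4-one F6. The (R)-alcohol 30 is left unreacted (at most half of the material); the prenyl alkene is not an allylic alcohol and should not be epoxidised.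

**Further compounds**

F1 | step 5 | methyl 2-(triisopropylsilyloxy)prop-2-enoate | C=C(O[Si](C(C)C)(C(C)C)C(C)C)C(=O)OC
F2 | step 5 | N-methoxy-N-methyl-2-(triisopropylsilyloxy)prop-2-enamide | C=C(O[Si](C(C)C)(C(C)C)C(C)C)C(=O)N(C)OC
F3 | step 5 | 6,6-diethoxy-2-(triisopropylsilyloxy)hex-1-en-3-one | C=C(O[Si](C(C)C)(C(C)C)C(C)C)C(=O)CCC(OCC)OCC
F4 | step 5 | 4-diazo-6,6-diethoxy-2-(triisopropylsilyloxy)hex-1-en-3-one | C=C(O[Si](C(C)C)(C(C)C)C(C)C)C(=O)C(=[N+]=[N-])CC(OCC)OCC
F5 | step 2 | 4,4-dichloro-2-(2,2-diethoxyethyl)-3-(triisopropylsilyloxy)cyclobut-2-en-1-one | CCOC(OCC)CC1=C(O[Si](C(C)C)(C(C)C)C(C)C)C(Cl)(Cl)C1=O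
F6 | step 16 | 6-{(2S)-2-hydroxy-2-[(2R)-2-methyloxiran-2-yl]ethyl}-8-(3-methylbut-2-enyl)-5,7-bis(triisopropylsilyloxy)-3-[4-(triisopropylsilyloxy)phenyl]-4H-chromen-4-one | C[C@@]4(CO4)[C@@H](O)Cc1c(O[Si](C(C)C)(C(C)C)C(C)C)c(CC=C(C)C)c2occ(-c3ccc(O[Si](C(C)C)(C(C)C)C(C)C)cc3)c(=O)c2c1O[Si](C(C)C)(C(C)C)C(C)C
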